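Set alpha beside the south-east run, the simulated flask nearest to it, and ask why each should end where it does.

| flask | E | Q | temperature | remark | time |
|---|---|---|---|---|---|
| north-east | 0.051 M | 0.024 M | −12 °C | run made earlier |  |
| south-east | 0.051 M | 0.097 M | 4 °C | run made earlier |  |
| east | 0.076 M | 0.0484 M | −12 °C | run made earlier |  |
| alpha | 0.051 M | 0.0484 M | 10 °C |  | 3.0 d |
| zeta | 0.051 M | 0.0484 M |  | at 10 °C until 20 h, from then on at −20 °C | 3.0 d |
| gamma | 0.051 M | 0.0484 M | −20 °C |  | 3.0 d |

| run | time / d | J / % | E / % |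
|---|---|---|---|
| north-east | 1.25 | 27.4 | 53.6 |
| north-east | 2.50 | 35.6 | 46.6 |
| north-east | 4.00 | 35.7 | 43.5 |
| north-east | 5.00 | 33.2 | 41.6 |
| north-east | 6.00 | 31.8 | 40.7 |
| north-east | 8.00 | 28.9 | 39.1 |
| south-east | 0.250 | 75.7 | 9.9 |
| south-east | 0.333 | 80.0 | 6.2 |
| south-east | 0.500 | 83.2 | 1.3 |
| south-east | 0.833 | 84.3 | 0.3 |
| south-east | 1.25 | 83.9 | 0.2 |
| south-east | 2.08 | 84.1 | 0 |
| south-east | 3.00 | 84.5 | 0.2 |
| east | 1.67 | 46.8 | 35.5 |
| east | 4.00 | 47.7 | 29.2 |
| east | 5.00 | 45.3 | 29.1 |
| east | 8.00 | 38.6 | 26.4 |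

(readings scatter by 0.3 percentage points)

- which flask leads in amount of J, in percent of the E charged ("all alike" within 1.5 percentage points) (alpha / zeta / gamma / all alike)
- how much J is there at the end, in percent of the E charged: alpha
- how much J is there at the end, in percent of the E charged: zeta
- how much J is there at the end, in percent of the E charged: gamma

- the numbers in the tables scatter with a standard deviation of 0.3 percentage points
- a reading or a percentage of J counts all its forms, free or not

Both flasks charge 0.051 M of E. The south-east run holds Q in excess (0.097 M): its E reads 0.2% at the end, and J stands flat from 84.3% at 0.833 d to 84.5% at 3.00 d. Alpha holds less Q than E (0.0484 M), so there Q is the limiting reagent. We therefore scale the flat share of the south-east run by Q charged per E charged: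

yield = 84.5% × 0.0484 M / 0.051 M = 80.2%

This plateau yield, the flat share times the limiting charge per E charged, is what we carry.

Does alpha get there in time? We integrate the second-order rate in closed form on the first south-east reading, counting the E lost as lost to Q:

k = ln(fraction of Q left / fraction of E left) / ((Q charge − E charge) × time) = 145 L mol⁻¹ d⁻¹

For nearly equal charges, the fraction of Q left after 3.0 d is:

1 / (1 + k × 0.0484 M × 3.0 d) = 4.53%

Alpha is warmer (10 °C against 4 °C), so we take that as the upper end and commit to about 80.2% for alpha. At −12 °C the north-east run has a plateau yield of 39.8% by the same scaling, yet its J reads 27.4% at 1.25 d, so J comes slowly in the cold. Gamma stands colder still, at −20 °C, and zeta has 20 h of its 3.0 d at alpha's temperature, so we rank both behind alpha.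

The forecast has zeta leading, with 69% for alpha, 72% for zeta and 54% for gamma. On the loss of J it says: “This decay probably has a higher Ea, perhaps sixfold faster at 10 °C.” Our alpha stands above its figure.

The flasks give 85.1% for alpha, 75.4% for zeta and 41.3% for gamma, so alpha leads.

    E + Q → D (k = 0.800 L mol⁻¹ h⁻¹, Ea = 49.0 kJ mol⁻¹)
    E ⇌ G (K = 0.320, k = 0.0440 h⁻¹, Ea = 89.0 kJ mol⁻¹, ΔH = −68.0 kJ mol⁻¹)
    G → L (k = 0.00250 h⁻¹, Ea = 86.0 kJ mol⁻¹)
    D → J (k = 0.0230 h⁻¹, Ea = 90.0 kJ mol⁻¹)
    Z ⇌ J, rate k5*(cs5 - [J]) while solid is left; crystals form when [J] > cs5 (solubility = 46.0 mM, k = 0.220 h⁻¹)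
    J ⇌ X (K = 2.90, k = 0.00120 h⁻¹, Ea = 90.0 kJ mol⁻¹, ΔH = −67.0 kJ mol⁻¹)
    (constants at −20 °C)

Alpha ends above the plateau yield, with 1.5% of its Q left and 8.46% as X. J plus X comes to 93.6%, against 94.9% for Q per E charged, and J is 91.0% of that sum. The south-east run with just its temperature moved to alpha's gives 90.7%, against 84.1% as it stands. Now take the neighbour of zeta charged with 0.012 M of Q, or 0.235 equiv. The same reckoning gives 19.9%, and that flask ends with 0.018% of its Q left and J at 20.2%.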